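The target is cut at its two ester C–O bonds to lutein and α-linolenic acid, and lutein at its only two carbon–oxygen bonds, C3–O on ring β and C3'–O on ring ε. Both are installed in one operation by a pair of carotenoid cytochrome P450 hydroxylases acting on the oxygen-free C40 hydrocarbon (6'R)-α-carotene, whose all-E polyene and single stereocentre C6' come from a C15 + C10 + C15 Wittig assembly. The step exploits the fact that the C3 methylene of ring β and the allylic C3' methylene of ring ε are the only positions to be functionalised, and that each end ring is the native guest of one enzyme, which sets 3R and 3'R.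

Key step: step 7

Remarks on the chemistry:
- The target is read as (3R,3'R,6'R)-lutein bis[(9Z,12Z,15Z)-octadeca-9,12,15-trienoate]. The descriptors and double-bond geometries of every structure used below were re-derived from the SMILES and agree with one another, so none needed correction.
- Assumption: (R)-α-ionone is bought as enantiopure natural-grade material.
- Precursor design: the hydrocarbon is handed to the enzymes only as the crystalline all-E, 6'R isomer in a micellar dispersion. The 2Z salts are removed by crystallisation and the hindered Z bonds from the Wittig steps are equilibrated thermally. Ring β is attached first, so the chiral ε salt is used once, in a non-statistical coupling.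
- All polyenes are handled under argon (air only in step 7), in dim light, with BHT.

Step 1
Reactants: 1 β-ionone
Product: 2 vinyl-β-ionol, (1E)-3-methyl-1-(2,6,6-trimethylcyclohex-1-en-1-yl)penta-1,4-dien-3-ol (racemic at the carbinol carbon)
Conditions: CH2=CHMgBr (1.3 equiv), THF, −20 → 0 °C; then H2O
Reagents that add atoms: vinylmagnesium bromide, C=C[Mg]Br
Why: Grignard 1,2-addition of the vinyl nucleophile to the ketone carbonyl of the dienone should outrun conjugate addition at low temperature; the new carbinol centre is formed racemic and is erased in step 2.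

Step 2
Reactants: 2 vinyl-β-ionol
Product: 3 β-C15 phosphonium bromide, [(2E,4E)-3-methyl-5-(2,6,6-trimethylcyclohex-1-en-1-yl)penta-2,4-dien-1-yl]triphenylphosphonium bromide
Conditions: PPh3·HBr (1.05 equiv), MeOH, 0 °C → rt; crystallisation (EtOAc)
Reagents that add atoms: triphenylphosphine hydrobromide, [Br-].[PH+](c1ccccc1)(c1ccccc1)c1ccccc1
Why: SN1'-type allylic substitution: HBr ionises the tertiary doubly allylic alcohol to a pentadienyl cation that triphenylphosphine captures at the unhindered terminal carbon, the 2E,4E salt being favoured thermodynamically and purified by crystallisation.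

Step 3
Reactants: 3 β-C15 phosphonium bromide; 4 (2E,4E,6E)-2,7-dimethylocta-2,4,6-trienedial (C10 dialdehyde, 3 equiv)
Product: 7 all-E 12'-apo-β-caroten-12'-al (C25 aldehyde), via β-C15 ylide 5 (not isolated), via 11Z-aldehyde 6 (not isolated)
Conditions: NaOMe (1.0 equiv, added slowly), MeOH/CH2Cl2, −10 °C → rt; then heptane, reflux, Ar; crystallisation
Reagents that add atoms: none
Why: Wittig olefination with the semi-stabilised allylic ylide 5; with the dialdehyde in excess, and because the remaining formyl group of the C25 product is deactivated by conjugation with the longer polyene, condensation should stop at one end, and the hindered 11Z bond of 6 should relax to E on heating.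

Step 4
Reactants: 8 (R)-α-ionone
Product: 9 vinyl-α-ionol, (1E)-3-methyl-1-[(1R)-2,6,6-trimethylcyclohex-2-en-1-yl]penta-1,4-dien-3-ol (both carbinol epimers)
Conditions: CH2=CHMgBr (1.3 equiv), THF, −20 → 0 °C; then H2O
Reagents that add atoms: vinylmagnesium bromide, C=C[Mg]Br
Why: Grignard 1,2-addition as in step 1; at low temperature carbonyl addition should be much faster than γ-deprotonation, so the ring stereocentre (R) is carried through unchanged.

Step 5
Reactants: 9 vinyl-α-ionol
Product: 10 ε-C15 phosphonium bromide, [(2E,4E)-3-methyl-5-[(1R)-2,6,6-trimethylcyclohex-2-en-1-yl]penta-2,4-dien-1-yl]triphenylphosphonium bromide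
Conditions: PPh3·HBr (1.05 equiv), MeOH, 0 °C; crystallisation
Reagents that add atoms: triphenylphosphine hydrobromide, [Br-].[PH+](c1ccccc1)(c1ccccc1)c1ccccc1
Why: SN1'-type allylic substitution as in step 2: the cation is confined to the side chain and is trapped by the phosphine at its terminus at low temperature before proton loss from the ring CH or migration of the ring double bond can occur, so the R centre should survive.

Step 6
Reactants: 10 ε-C15 phosphonium bromide (1.1 equiv); 7 all-E 12'-apo-β-caroten-12'-al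
Product: 13 (6'R)-α-carotene (all-E), via ε-C15 ylide 11 (not isolated), via 11'Z-α-carotene 12 (not isolated)
Conditions: NaOMe, MeOH/CH2Cl2, 0 °C → rt; then heptane, reflux, Ar; crystallisation (CH2Cl2/MeOH)
Reagents that add atoms: none
Why: Wittig olefination of the polyenal 7 by ylide 11 forms the C11'=C12' bond, and heating equilibrates the hindered 11'Z isomer 12 to the all-E polyene; the ring ε CH is not acidic enough to be touched by methoxide, so 6'R is retained.

Step 7
Reactants: 13 (6'R)-α-carotene
Product: 15 (3R,3'R,6'R)-lutein, via zeinoxanthin 14 (not isolated)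
Conditions: CYP97A3 and CYP97C1 (recombinant, Arabidopsis thaliana), spinach ferredoxin, ferredoxin–NADP+ reductase, NADP+ (cat.), D-glucose, glucose dehydrogenase, catalase, air, 13 in Tween 80 micelles, KH2PO4/K2HPO4 buffer pH 7.5, 28 °C, dark
Reagents that add atoms: dioxygen, O=O
Why: In each enzyme the haem is reduced by NADPH through ferredoxin–NADP+ reductase and ferredoxin, binds O2 and is converted to the oxo-iron porphyrin radical cation (tetravalent iron), which abstracts one hydrogen atom from the ring CH2 held over it, and the carbon radical recombines with the iron-bound hydroxyl on the same face (oxygen rebound), so C–H becomes C–OH with retention. The closest known reaction type is cytochrome P450 C–H hydroxylation, here the native two-enzyme sequence of plant lutein biosynthesis, which has been reproduced with recombinant enzymes and in engineered microbes. No ring is closed. The 3R centre is dictated by the active site of the ring β hydroxylase CYP97A3, which acts first to give zeinoxanthin 14, and the 3'R centre by the active site of the ring ε hydroxylase CYP97C1, which takes on 14; the existing 6'R centre is not touched and the substrate itself exerts no control. The step needs site selectivity for C3 over the allylic C4, and for C3' over C2' and the doubly allylic C6', with no attack on the polyene; this is secured by the substrate tunnels, which seat each end ring with C3 nearest the iron and fit only the all-E C40 chain, which is why 13 is supplied as the pure all-E 6'R hydrocarbon in micelles.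

Step 8
Reactants: 15 (3R,3'R,6'R)-lutein; 16 α-linolenic acid (2.6 equiv)
Product: 19 lutein di-α-linolenate (target), via lutein 3-monolinolenate 17 (not isolated), via lutein 3'-monolinolenate 18 (not isolated)
Conditions: DCC (2.8 equiv), DMAP (0.3 equiv), CH2Cl2, 0 °C → rt, Ar, dark, BHT
Reagents that add atoms: none
Why: Steglich esterification: the carbodiimide activates the acid as an O-acylisourea, DMAP relays the acyl group to both secondary hydroxyls in either order, and since no C–O bond at C3 or C3' is broken and the medium is neutral, 3R, 3'R, 6'R and all double-bond geometries should be retained.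

Compound list
1 | β-ionone, (3E)-4-(2,6,6-trimethylcyclohex-1-en-1-yl)but-3-en-2-one | CC(=O)/C=C/C1=C(C)CCCC1(C)C | starting material
2 | vinyl-β-ionol, (1E)-3-methyl-1-(2,6,6-trimethylcyclohex-1-en-1-yl)penta-1,4-dien-3-ol (racemic) | C=CC(C)(O)/C=C/C1=C(C)CCCC1(C)C | intermediate
3 | β-C15 phosphonium bromide, [(2E,4E)-3-methyl-5-(2,6,6-trimethylcyclohex-1-en-1-yl)penta-2,4-dien-1-yl]triphenylphosphonium bromide | [Br-].CC1=C(/C=C/C(C)=C/C[P+](c2ccccc2)(c2ccccc2)c2ccccc2)C(C)(C)CCC1 | intermediate
4 | (2E,4E,6E)-2,7-dimethylocta-2,4,6-trienedial (C10 dialdehyde) | O=C/C(C)=C/C=C/C=C(C)/C=O | starting material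
5 | β-C15 ylide, the phosphonium ylide of 3 (carbanion on the CH next to phosphorus) | CC1=C(/C=C/C(C)=C/[CH-][P+](c2ccccc2)(c2ccccc2)c2ccccc2)C(C)(C)CCC1 | intermediate
6 | (11Z)-12'-apo-β-caroten-12'-al | CC1=C(/C=C/C(C)=C/C=C\C(C)=C\C=C\C=C(C)\C=O)C(C)(C)CCC1 | intermediate
7 | all-E 12'-apo-β-caroten-12'-al, (2E,4E,6E,8E,10E,12E)-2,7,11-trimethyl-13-(2,6,6-trimethylcyclohex-1-en-1-yl)trideca-2,4,6,8,10,12-hexaenal | CC1=C(/C=C/C(C)=C/C=C/C(C)=C/C=C/C=C(C)/C=O)C(C)(C)CCC1 | intermediate
8 | (R)-α-ionone, (3E)-4-[(1R)-2,6,6-trimethylcyclohex-2-en-1-yl]but-3-en-2-one | CC(=O)/C=C/[C@H]1C(C)=CCCC1(C)C | starting material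
9 | vinyl-α-ionol, (1E)-3-methyl-1-[(1R)-2,6,6-trimethylcyclohex-2-en-1-yl]penta-1,4-dien-3-ol (both carbinol epimers) | C=CC(C)(O)/C=C/[C@H]1C(C)=CCCC1(C)C | intermediate
10 | ε-C15 phosphonium bromide, [(2E,4E)-3-methyl-5-[(1R)-2,6,6-trimethylcyclohex-2-en-1-yl]penta-2,4-dien-1-yl]triphenylphosphonium bromide | [Br-].c1ccccc1[P+](c1ccccc1)(c1ccccc1)C/C=C(C)/C=C/[C@H]1C(C)=CCCC1(C)C | intermediate
11 | ε-C15 ylide, the phosphonium ylide of 10 | c1ccccc1[P+](c1ccccc1)(c1ccccc1)[CH-]/C=C(C)/C=C/[C@H]1C(C)=CCCC1(C)C | intermediate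
12 | (11'Z,6'R)-α-carotene | CC1=C(/C=C/C(C)=C/C=C/C(C)=C/C=C/C=C(C)/C=C\C=C(C)\C=C\[C@H]2C(C)=CCCC2(C)C)C(C)(C)CCC1 | intermediate
13 | (6'R)-α-carotene, all-E (6'R)-β,ε-carotene | CC1=C(/C=C/C(C)=C/C=C/C(C)=C/C=C/C=C(C)/C=C/C=C(C)/C=C/[C@H]2C(C)=CCCC2(C)C)C(C)(C)CCC1 | intermediate
14 | zeinoxanthin, (3R,6'R)-β,ε-caroten-3-ol | O[C@@H]1CC(C)=C(/C=C/C(C)=C/C=C/C(C)=C/C=C/C=C(C)/C=C/C=C(C)/C=C/[C@H]2C(C)=CCCC2(C)C)C(C)(C)C1 | intermediate
15 | (3R,3'R,6'R)-lutein, (3R,3'R,6'R)-β,ε-carotene-3,3'-diol | O[C@@H]1CC(C)=C(/C=C/C(C)=C/C=C/C(C)=C/C=C/C=C(C)/C=C/C=C(C)/C=C/[C@H]2C(C)=C[C@H](O)CC2(C)C)C(C)(C)C1 | intermediate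
16 | α-linolenic acid, (9Z,12Z,15Z)-octadeca-9,12,15-trienoic acid | CC/C=C\C/C=C\C/C=C\CCCCCCCC(=O)O | starting material
17 | lutein 3-monolinolenate (ester on ring β, free 3'-OH) | CC/C=C\C/C=C\C/C=C\CCCCCCCC(=O)O[C@@H]1CC(C)=C(/C=C/C(C)=C/C=C/C(C)=C/C=C/C=C(C)/C=C/C=C(C)/C=C/[C@H]2C(C)=C[C@H](O)CC2(C)C)C(C)(C)C1 | intermediate
18 | lutein 3'-monolinolenate (ester on ring ε, free 3-OH) | O[C@@H]1CC(C)=C(/C=C/C(C)=C/C=C/C(C)=C/C=C/C=C(C)/C=C/C=C(C)/C=C/[C@H]2C(C)=C[C@H](OC(=O)CCCCCCC/C=C\C/C=C\C/C=C\CC)CC2(C)C)C(C)(C)C1 | intermediate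
19 | (3R,3'R,6'R)-lutein bis[(9Z,12Z,15Z)-octadeca-9,12,15-trienoate] | CC/C=C\C/C=C\C/C=C\CCCCCCCC(=O)O[C@@H]1CC(C)=C(/C=C/C(C)=C/C=C/C(C)=C/C=C/C=C(C)/C=C/C=C(C)/C=C/[C@H]2C(C)=C[C@H](OC(=O)CCCCCCC/C=C\C/C=C\C/C=C\CC)CC2(C)C)C(C)(C)C1 | target

Total step count: 8
Longest linear sequence: 6 steps (steps 1, 2, 3, 6, 7, 8)

Steps most likely to fail

Step 7. The water-insoluble hydrocarbon may not reach the two active sites, electron transfer may uncouple so that reductant is spent without oxygen transfer, or the cascade may stall after the first hydroxylation. The fallback gives up late-stage C–H oxidation and brings both oxygens in with the end groups; it sets out from 4 and 8 and comes back at 15. Dialdehyde 4 (excess) would be condensed under the conditions of step 3 with [(2E,4E)-5-[(4R)-4-hydroxy-2,6,6-trimethylcyclohex-1-en-1-yl]-3-methylpenta-2,4-dien-1-yl]triphenylphosphonium bromide F1, purchased as the established zeaxanthin end-group salt, to give (3R)-3-hydroxy-12'-apo-β-caroten-12'-al F2. In parallel, 8 would be hydroxylated at its allylic ring CH2 by the known trans-selective microbial oxidation of α-ionone (whole cells with an engineered P450 BM3 variant) to (3R,6R)-3-hydroxy-α-ionone F3, with any cis diastereomer removed by chromatography. Vinylmagnesium bromide (2.5 equiv, THF, −20 °C) would give (1E)-1-[(1R,4R)-4-hydroxy-2,6,6-trimethylcyclohex-2-en-1-yl]-3-methylpenta-1,4-dien-3-ol F4. PPh3·HBr in MeOH at 0 °C, where the tertiary doubly allylic hydroxyl should ionise well before the ring hydroxyl, would give [(2E,4E)-5-[(1R,4R)-4-hydroxy-2,6,6-trimethylcyclohex-2-en-1-yl]-3-methylpenta-2,4-dien-1-yl]triphenylphosphonium bromide F5. Wittig coupling of F5 with F2 (NaOMe, MeOH/CH2Cl2), then thermal equilibration of the hindered Z bond, should deliver 15.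

Step 5. The acid may move the ring ε double bond into conjugation or cause proton loss from the cation, eroding the configuration at the ring CH, or the control of the 2E/2Z geometry may be poor. The fallback avoids any carbocation; it sets out from 8 and comes back at 10. Horner–Wadsworth–Emmons reaction of 8 with triethyl phosphonoacetate (NaH, THF, 0 °C) would give ethyl (2E,4E)-3-methyl-5-[(1R)-2,6,6-trimethylcyclohex-2-en-1-yl]penta-2,4-dienoate F6, the 2E isomer being separated by chromatography. Reduction with i-Bu2AlH (CH2Cl2, −78 °C) would give (2E,4E)-3-methyl-5-[(1R)-2,6,6-trimethylcyclohex-2-en-1-yl]penta-2,4-dien-1-ol F7. PBr3/pyridine (Et2O, −20 °C) would give (2E,4E)-1-bromo-3-methyl-5-[(1R)-2,6,6-trimethylcyclohex-2-en-1-yl]penta-2,4-diene F8, and PPh3 in toluene at rt should precipitate 10.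

Step 8. The coupling may stall at the monoesters through O→N acyl migration of the activated acid, and removal of the urea may cost sensitive material. The fallback pre-activates the acid in a separate operation; it sets out from 16 and comes back at 19. Oxalyl chloride (cat. DMF, CH2Cl2, 0 °C) would convert 16 into α-linolenoyl chloride F9, which would acylate 15 in CH2Cl2/pyridine with catalytic DMAP at 0 °C to give 19.

Further compounds
F1 | step 7 | [(2E,4E)-5-[(4R)-4-hydroxy-2,6,6-trimethylcyclohex-1-en-1-yl]-3-methylpenta-2,4-dien-1-yl]triphenylphosphonium bromide | [Br-].O[C@@H]1CC(C)=C(/C=C/C(C)=C/C[P+](c2ccccc2)(c2ccccc2)c2ccccc2)C(C)(C)C1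
F2 | step 7 | (3R)-3-hydroxy-12'-apo-β-caroten-12'-al | O[C@@H]1CC(C)=C(/C=C/C(C)=C/C=C/C(C)=C/C=C/C=C(C)/C=O)C(C)(C)C1
F3 | step 7 | (3R,6R)-3-hydroxy-α-ionone, (3E)-4-[(1R,4R)-4-hydroxy-2,6,6-trimethylcyclohex-2-en-1-yl]but-3-en-2-one | CC(=O)/C=C/[C@H]1C(C)=C[C@H](O)CC1(C)C
F4 | step 7 | (1E)-1-[(1R,4R)-4-hydroxy-2,6,6-trimethylcyclohex-2-en-1-yl]-3-methylpenta-1,4-dien-3-ol | C=CC(C)(O)/C=C/[C@H]1C(C)=C[C@H](O)CC1(C)C
F5 | step 7 | [(2E,4E)-5-[(1R,4R)-4-hydroxy-2,6,6-trimethylcyclohex-2-en-1-yl]-3-methylpenta-2,4-dien-1-yl]triphenylphosphonium bromide | [Br-].c1ccccc1[P+](c1ccccc1)(c1ccccc1)C/C=C(C)/C=C/[C@H]1C(C)=C[C@H](O)CC1(C)C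
F6 | step 5 | ethyl (2E,4E)-3-methyl-5-[(1R)-2,6,6-trimethylcyclohex-2-en-1-yl]penta-2,4-dienoate | CCOC(=O)/C=C(C)/C=C/[C@H]1C(C)=CCCC1(C)C
F7 | step 5 | (2E,4E)-3-methyl-5-[(1R)-2,6,6-trimethylcyclohex-2-en-1-yl]penta-2,4-dien-1-ol | OC/C=C(C)/C=C/[C@H]1C(C)=CCCC1(C)C
F8 | step 5 | (2E,4E)-1-bromo-3-methyl-5-[(1R)-2,6,6-trimethylcyclohex-2-en-1-yl]penta-2,4-diene | BrC/C=C(C)/C=C/[C@H]1C(C)=CCCC1(C)C
F9 | step 8 | α-linolenoyl chloride, (9Z,12Z,15Z)-octadeca-9,12,15-trienoyl chloride | CC/C=C\C/C=C\C/C=C\CCCCCCCC(=O)Cl
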